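Each exchange takes one incoming ligand out of solution, so a flask can be booked by one number, the exchange count: the mean number of exchanges per complex charged. [incoming ligand] is then its charge minus the count times the complex charged.

| flask | starting complex | incoming ligand | remark | time |
|---|---|---|---|---|
| midnight | 0.17 M | 0.625 M | run made earlier |  |
| alder | 0.25 M | 0.625 M |  | 8.0 d |
| cedar | 0.25 M | 0.750 M |  | 8.0 d |
| larch | 0.25 M | 1.00 M |  | 8.0 d |

midnight run (percent of the starting complex charged)

| time / d | complex with two exchanged / % | complex with one exchanged / % |
|---|---|---|
| 0.417 | 17 | 44 |
| 0.833 | 24 | 48 |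
| 1.25 | 25 | 47 |
| 2.50 | 26 | 42 |
| 5.00 | 30 | 26 |

(standard deviation of a reading: 1.5 percentage points)

- the earlier runs were read with a standard deviation of 1.5 percentage points
- no earlier run changes the charge of incoming ligand; that part of a forecast is a guess

- how much complex with two exchanged is there at the end, in percent of the starting complex charged: for each flask in turn (alder, cedar, larch)

The meeting took the midnight run first. I, writing the minutes, proposed booking the part of the complex missing from both columns as complex with three exchanged, an assumption, that species having no column in the run. The midnight count then comes to 1.90 at 2.50 d and 2.18 at 5.00 d, with [incoming ligand] going from 0.302 M to 0.254 M. Those readings give 2.80 × 10⁻⁴ L mol⁻¹ min⁻¹ for the exchange pace, the rise of the count with time divided by the mean [incoming ligand] over the stretch, and that figure carries the scatter of the readings.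

I then started each flask from the midnight count at 2.50 d, a second assumption, and carried the pace on to 8.0 d. In larch, a first round with [incoming ligand] held at the value this booking gives it at 2.50 d yields 3.06, more than the 3 exchanges a complex can take. Putting the [incoming ligand] that this count leaves back into the mean gives 2.74. The same two rounds give 2.14 for alder and 2.34 for cedar. On this booking, complex with two exchanged, an intermediate, can stand at no more than 3 minus the count, which puts my estimate for larch under 25.9%, and my judgement was that the yield would fall as the ligand charge rises.

The forecaster argued the opposite direction, giving 25%, 31% and 40%, “Assuming the final yield scales roughly with this ratio”, and the larch figure stands higher than my ceiling.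

The flasks gave 27.5%, 25.6% and 19.5%.

    starting complex + incoming ligand ⇌ leaving ligand + complex with one exchanged (K = 38.0, k = 0.00400 L mol⁻¹ min⁻¹)
    complex with one exchanged + incoming ligand ⇌ leaving ligand + complex with two exchanged (K = 0.310, k = 0.00240 L mol⁻¹ min⁻¹)
    complex with two exchanged + incoming ligand ⇌ leaving ligand + complex with three exchanged (K = 0.660, k = 0.00130 L mol⁻¹ min⁻¹)
    starting complex ⇌ dormant form (K = 0.340, k = 0.00170 min⁻¹)
    leaving ligand + starting complex → side product (k = 4.40 × 10⁻⁴ L mol⁻¹ min⁻¹)
    leaving ligand → by-product carried off (k = 3.70 × 10⁻⁴ min⁻¹)

In alder, from 4.00 d to 8.00 d, complex with one exchanged fell from 45.5% to 31.5% and complex with three exchanged rose from 23.1% to 36.9%, while complex with two exchanged went from 26.4% to 27.5% and the exchange pace, read as 2.80 × 10⁻⁴ L mol⁻¹ min⁻¹ from the midnight run, came to 3.03 × 10⁻⁴ L mol⁻¹ min⁻¹. In larch over the same days, complex with two exchanged fell from 26.0% to 19.5% and complex with three exchanged rose from 46.3% to 68.0%, with 36.7% of its charge of incoming ligand still there at 8.00 d, and the pace came to 1.56 × 10⁻⁴ L mol⁻¹ min⁻¹.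

Readings and results stem from a simulated flask for an exercise.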